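**Retrosynthetic overview**
- C6–O ester bond last: the macrocyclic 6-hydroxy-8,12-olide is acylated with (R)-3-silyloxy-2-methylenebutanoic acid, made from (R)-but-3-yn-2-ol by Markovnikov hydrocarboxylation.
- Ten-membered carbocycle (third ring, closed last) and the α-methylene lactone together: intramolecular CrCl2 Barbier allylation (C6–C7) of a 3-(bromomethyl)butenolide onto a (Z)-enal; C6 and C7 are set from C8.
- Butenolide (second ring): acylation of the C8 carbinol with 2-(bromomethyl)acrylic acid, then ring-closing metathesis (C7=C11).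
- 3(2H)-Furanone (first ring) and quaternary C10: gold-catalysed heterocyclization of an α-hydroxy-α-alkynyl ketone with 1,2-methyl shift (α-ketol type) and chirality transfer from the carbinol.
- Acyclic chain: enantioselective mono-alkynylation of biacetyl with the silylated (Z)-enynol (C1–C2), then Ipc-boron aldol with acrolein (C8–C9, sets C8).

Assumption: the target is (4Z,6R,7R,8S,10R,3′R) as drawn (germacrane numbering), and the ligand in step 2 and the borane in step 3 are defined as the enantiomers that give (3R)-4 and (3S,6R)-8, respectively.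

**Step 1**
Reactants: 1 (Z)-3-methylpent-2-en-4-yn-1-ol
Product: 2 (Z)-tert-butyldimethyl[(3-methylpent-2-en-4-yn-1-yl)oxy]silane
Conditions: TBSCl, imidazole, DMF, 0 °C to rt
Reagents that add atoms: tert-butyldimethylsilyl chloride, CC(C)(C)[Si](C)(C)Cl
Why: Standard imidazole-promoted silylation of the primary allylic alcohol; the bulky silyl ether also blocks the known cycloisomerization of (Z)-enynols to furans in the later metal-catalysed steps.

**Step 2**
Reactants: 2 (Z)-tert-butyldimethyl[(3-methylpent-2-en-4-yn-1-yl)oxy]silane; 3 butane-2,3-dione (biacetyl)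
Product: 4 (3R,6Z)-8-[(tert-butyldimethylsilyl)oxy]-3-hydroxy-3,6-dimethyloct-6-en-4-yn-2-one
Conditions: [Cu(MeCN)4]PF6 (5 mol %), the appropriate DTBM-SEGPHOS enantiomer (6 mol %), Et3N (20 mol %), 3 (3 equiv), toluene, −20 °C
Reagents that add atoms: none
Why: Proposed new method: a monovalent copper acetylide, formed reversibly from 2 by amine-assisted deprotonation at the bisphosphine–copper centre, adds to one of the two homotopic, mutually activated carbonyl groups of biacetyl, so the only selection is the enantioface (set by the C2-symmetric ligand pocket, giving the (R)-carbinol), the copper alkoxide is protonated by the next alkyne to turn the catalyst over, and the product, now an ordinary ketone, does not add a second time; the closest known reactions are the copper- and zinc-catalysed enantioselective alkynylations of α-keto esters, trifluoromethyl ketones and isatins, which have not been shown for an enolizable acyclic 1,2-diketone.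

**Step 3**
Reactants: 4 (3R,6Z)-8-[(tert-butyldimethylsilyl)oxy]-3-hydroxy-3,6-dimethyloct-6-en-4-yn-2-one; 5 acrolein
Product: 8 (3S,6R,9Z)-11-[(tert-butyldimethylsilyl)oxy]-3,6-dihydroxy-6,9-dimethylundeca-1,9-dien-7-yn-5-one, via bis-borinate enolate 6 (not isolated), via bis-borinate aldolate 7 (not isolated)
Conditions: Ipc2BCl (2.3 equiv, enantiomer giving the required C8 configuration), Et3N (3 equiv), Et2O, −78 to 0 °C; 5, −78 to −20 °C; then H2O2, pH 7 buffer, MeOH, 0 °C
Reagents that add atoms: none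
Why: Paterson-type Ipc-boron aldol in which the excess borane first caps the tertiary hydroxyl as its borinate and then enolizes the only enolizable (methyl) side, and the enol borinate adds 1,2 to the Si face of acrolein under reagent control to set (S)-C8, the buffered oxidative work-up freeing the diol without touching the silyl ether, alkyne or alkenes.

**Step 4**
Reactants: 8 (3S,6R,9Z)-11-[(tert-butyldimethylsilyl)oxy]-3,6-dihydroxy-6,9-dimethylundeca-1,9-dien-7-yn-5-one; 9 2-(bromomethyl)acrylic acid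
Product: 10 (3S,6R,9Z)-11-[(tert-butyldimethylsilyl)oxy]-6-hydroxy-6,9-dimethyl-5-oxoundeca-1,9-dien-7-yn-3-yl 2-(bromomethyl)acrylate
Conditions: DIC, DMAP (5 mol %), CH2Cl2, −20 to 0 °C
Reagents that add atoms: none
Why: Steglich esterification acylates the secondary allylic C8 hydroxyl and leaves the hindered tertiary carbinol free, while low temperature and only 5 mol % DMAP keep the β-acyloxy ketone from eliminating and the allylic bromide from being displaced.

**Step 5**
Reactants: 10 (3S,6R,9Z)-11-[(tert-butyldimethylsilyl)oxy]-6-hydroxy-6,9-dimethyl-5-oxoundeca-1,9-dien-7-yn-3-yl 2-(bromomethyl)acrylate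
Product: 11 (2S)-1-[(2R)-5-[(2Z)-4-[(tert-butyldimethylsilyl)oxy]but-2-en-2-yl]-2-methyl-3-oxo-2,3-dihydrofuran-2-yl]but-3-en-2-yl 2-(bromomethyl)acrylate
Conditions: AuCl3 (5 mol %), CH2Cl2, 23 °C
Reagents that add atoms: none
Why: Kirsch-type heterocyclization/1,2-migration: π-acid activation of the alkyne triggers 5-endo-dig attack of the ketone oxygen to give a cyclic oxocarbenium ion, into which the methyl group of the adjacent carbinol shifts suprafacially (α-ketol/semipinacol-type 1,2-shift), so the (R)-carbinol configuration is relayed to (R)-C10 while the carbinol carbon becomes the C1 ketone and protodeauration frees the catalyst.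

**Step 6**
Reactants: 11 (2S)-1-[(2R)-5-[(2Z)-4-[(tert-butyldimethylsilyl)oxy]but-2-en-2-yl]-2-methyl-3-oxo-2,3-dihydrofuran-2-yl]but-3-en-2-yl 2-(bromomethyl)acrylate
Product: 12 (5S)-3-(bromomethyl)-5-{[(2R)-5-[(2Z)-4-[(tert-butyldimethylsilyl)oxy]but-2-en-2-yl]-2-methyl-3-oxo-2,3-dihydrofuran-2-yl]methyl}furan-2(5H)-one
Conditions: second-generation Grubbs catalyst (H2IMes)(PCy3)Cl2Ru=CHPh (5 mol %), toluene, 80 °C
Reagents that add atoms: none
Why: Ring-closing metathesis between the terminal vinyl group and the 1,1-disubstituted acrylate closes the five-membered butenolide (C7=C11) with loss of ethene, the trisubstituted alkene, the furanone enone and the allylic bromide being poor metathesis partners and C8 untouched.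

**Step 7**
Reactants: 12 (5S)-3-(bromomethyl)-5-{[(2R)-5-[(2Z)-4-[(tert-butyldimethylsilyl)oxy]but-2-en-2-yl]-2-methyl-3-oxo-2,3-dihydrofuran-2-yl]methyl}furan-2(5H)-one
Product: 13 (5S)-3-(bromomethyl)-5-{[(2R)-5-[(2Z)-4-hydroxybut-2-en-2-yl]-2-methyl-3-oxo-2,3-dihydrofuran-2-yl]methyl}furan-2(5H)-one
Conditions: HF (48 % aq.), MeCN, 0 °C
Reagents that add atoms: none
Why: Acidic fluoride-mediated desilylation cleaves the primary silyl ether without base, so the allylic bromide and the base-sensitive γ-stereocentre (C8) of the butenolide survive.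

**Step 8**
Reactants: 13 (5S)-3-(bromomethyl)-5-{[(2R)-5-[(2Z)-4-hydroxybut-2-en-2-yl]-2-methyl-3-oxo-2,3-dihydrofuran-2-yl]methyl}furan-2(5H)-one
Product: 14 (2Z)-3-[(5R)-5-{[(2S)-4-(bromomethyl)-5-oxo-2,5-dihydrofuran-2-yl]methyl}-5-methyl-4-oxo-4,5-dihydrofuran-2-yl]but-2-enal
Conditions: MnO2, CH2Cl2, 23 °C; used crude
Reagents that add atoms: none
Why: Allylic oxidation with MnO2 converts only the allylic alcohol into the enal under neutral heterogeneous conditions that preserve the Z geometry, the bromide and the butenolide.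

**Step 9**
Reactants: 14 (2Z)-3-[(5R)-5-{[(2S)-4-(bromomethyl)-5-oxo-2,5-dihydrofuran-2-yl]methyl}-5-methyl-4-oxo-4,5-dihydrofuran-2-yl]but-2-enal
Product: 15 (4Z,6R,7S,8S,10R)-6-hydroxy-1-oxo-3,10-epoxygermacra-2,4,11(13)-trien-12,8-olide
Conditions: CrCl2 (10 equiv), THF, syringe-pump addition to 1 mM, 23 °C; aq. NH4Cl
Reagents that add atoms: none
Why: Intramolecular Nozaki–Hiyama/Barbier allylation: the allylchromium formed at C13 adds through C7 to the tethered aldehyde, attack anti to the C9 substituent of the butenolide giving the trans-fused 8,12-lactone (7S) and a chair-like six-membered transition state with the enal substituent equatorial giving the 6,7-anti (6R) carbinol, which closes the ten-membered ring and unveils the α-methylene lactone in one operation.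

**Step 10**
Reactants: 16 (R)-but-3-yn-2-ol
Product: 17 (R)-(but-3-yn-2-yloxy)(tert-butyl)dimethylsilane
Conditions: TBSCl, imidazole, CH2Cl2, 0 °C to rt
Reagents that add atoms: tert-butyldimethylsilyl chloride, CC(C)(C)[Si](C)(C)Cl
Why: Standard silylation that leaves the chiral-pool (R) centre untouched.

**Step 11**
Reactants: 17 (R)-(but-3-yn-2-yloxy)(tert-butyl)dimethylsilane
Product: 18 (R)-3-[(tert-butyldimethylsilyl)oxy]-2-methylenebutanoic acid
Conditions: Pd(OAc)2 (5 mol %), Xantphos (10 mol %), HCO2H (1.5 equiv), Ac2O (20 mol %), toluene, 80 °C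
Reagents that add atoms: formic acid, O=CO
Why: Palladium-catalysed hydrocarboxylation of a terminal alkyne with formic acid: the palladium hydride adds with Markovnikov regiochemistry and carbonylation by CO released in situ gives the 2-substituted acrylic acid, the stereocentre not being involved and the secondary silyl ether tolerating the weak acid.

**Step 12**
Reactants: 15 (4Z,6R,7S,8S,10R)-6-hydroxy-1-oxo-3,10-epoxygermacra-2,4,11(13)-trien-12,8-olide; 18 (R)-3-[(tert-butyldimethylsilyl)oxy]-2-methylenebutanoic acid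
Product: 19 (4Z,6R,7R,8S,10R)-6-{[(3R)-3-[(tert-butyldimethylsilyl)oxy]-2-methylenebutanoyl]oxy}-1-oxo-3,10-epoxygermacra-2,4,11(13)-trien-12,8-olide
Conditions: DIC, DMAP (20 mol %), CH2Cl2, 0 °C to rt
Reagents that add atoms: none
Why: Steglich esterification of the secondary allylic C6 hydroxyl proceeds with retention at C6 and at the side-chain centre, silyl protection of the acid's hydroxyl preventing self-acylation.

**Step 13**
Reactants: 19 (4Z,6R,7R,8S,10R)-6-{[(3R)-3-[(tert-butyldimethylsilyl)oxy]-2-methylenebutanoyl]oxy}-1-oxo-3,10-epoxygermacra-2,4,11(13)-trien-12,8-olide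
Product: 20 (4Z,6R,7R,8S,10R)-6-{[(3R)-3-hydroxy-2-methylenebutanoyl]oxy}-1-oxo-3,10-epoxygermacra-2,4,11(13)-trien-12,8-olide (CNP0266753.1)
Conditions: HF·pyridine, THF, 0 °C to rt
Reagents that add atoms: none
Why: Buffered fluoride-mediated desilylation removes the secondary silyl ether under non-basic conditions that spare the α-methylene lactone, the acrylate ester and the furanone.

**Compound list**
1 | (Z)-3-methylpent-2-en-4-yn-1-ol | C#C/C(C)=C\CO | starting material
2 | (Z)-tert-butyldimethyl[(3-methylpent-2-en-4-yn-1-yl)oxy]silane | C#C/C(C)=C\CO[Si](C)(C)C(C)(C)C | intermediate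
3 | butane-2,3-dione (biacetyl) | CC(=O)C(C)=O | starting material
4 | (3R,6Z)-8-[(tert-butyldimethylsilyl)oxy]-3-hydroxy-3,6-dimethyloct-6-en-4-yn-2-one | CC(=O)[C@](C)(O)C#C/C(C)=C\CO[Si](C)(C)C(C)(C)C | intermediate
5 | acrolein (prop-2-enal) | C=CC=O | starting material
6 | bis-borinate enolate: 2-O,3-O-bis(diisopinocampheylboryl) enolate of 4 (the structures of 6 and 7 do not show the hand of the Ipc groups) | C=C(OB(C1CC2CC(C1C)C2(C)C)C1CC2CC(C1C)C2(C)C)[C@](C)(OB(C1CC2CC(C1C)C2(C)C)C1CC2CC(C1C)C2(C)C)C#C/C(C)=C\CO[Si](C)(C)C(C)(C)C | intermediate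
7 | bis-borinate aldolate: 3-O,6-O-bis(diisopinocampheylboryl) derivative of 8 | C=C[C@@H](OB(C1CC2CC(C1C)C2(C)C)C1CC2CC(C1C)C2(C)C)CC(=O)[C@](C)(OB(C1CC2CC(C1C)C2(C)C)C1CC2CC(C1C)C2(C)C)C#C/C(C)=C\CO[Si](C)(C)C(C)(C)C | intermediate
8 | (3S,6R,9Z)-11-[(tert-butyldimethylsilyl)oxy]-3,6-dihydroxy-6,9-dimethylundeca-1,9-dien-7-yn-5-one | C=C[C@@H](O)CC(=O)[C@](C)(O)C#C/C(C)=C\CO[Si](C)(C)C(C)(C)C | intermediate
9 | 2-(bromomethyl)acrylic acid | C=C(CBr)C(=O)O | starting material
10 | (3S,6R,9Z)-11-[(tert-butyldimethylsilyl)oxy]-6-hydroxy-6,9-dimethyl-5-oxoundeca-1,9-dien-7-yn-3-yl 2-(bromomethyl)acrylate | C=C[C@@H](OC(=O)C(=C)CBr)CC(=O)[C@](C)(O)C#C/C(C)=C\CO[Si](C)(C)C(C)(C)C | intermediate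
11 | (2S)-1-[(2R)-5-[(2Z)-4-[(tert-butyldimethylsilyl)oxy]but-2-en-2-yl]-2-methyl-3-oxo-2,3-dihydrofuran-2-yl]but-3-en-2-yl 2-(bromomethyl)acrylate | C=C[C@@H](OC(=O)C(=C)CBr)C[C@@]1(C)OC(=CC1=O)/C(C)=C\CO[Si](C)(C)C(C)(C)C | intermediate
12 | (5S)-3-(bromomethyl)-5-{[(2R)-5-[(2Z)-4-[(tert-butyldimethylsilyl)oxy]but-2-en-2-yl]-2-methyl-3-oxo-2,3-dihydrofuran-2-yl]methyl}furan-2(5H)-one | BrCC1=C[C@H](C[C@@]2(C)OC(=CC2=O)/C(C)=C\CO[Si](C)(C)C(C)(C)C)OC1=O | intermediate
13 | (5S)-3-(bromomethyl)-5-{[(2R)-5-[(2Z)-4-hydroxybut-2-en-2-yl]-2-methyl-3-oxo-2,3-dihydrofuran-2-yl]methyl}furan-2(5H)-one | BrCC1=C[C@H](C[C@@]2(C)OC(=CC2=O)/C(C)=C\CO)OC1=O | intermediate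
14 | (2Z)-3-[(5R)-5-{[(2S)-4-(bromomethyl)-5-oxo-2,5-dihydrofuran-2-yl]methyl}-5-methyl-4-oxo-4,5-dihydrofuran-2-yl]but-2-enal | BrCC1=C[C@H](C[C@@]2(C)OC(=CC2=O)/C(C)=C\C=O)OC1=O | intermediate
15 | (4Z,6R,7S,8S,10R)-6-hydroxy-1-oxo-3,10-epoxygermacra-2,4,11(13)-trien-12,8-olide | C=C1C(=O)O[C@H]2C[C@@]3(C)OC(=CC3=O)/C(C)=C\[C@@H](O)[C@H]12 | intermediate
16 | (R)-but-3-yn-2-ol | C[C@@H](O)C#C | starting material
17 | (R)-(but-3-yn-2-yloxy)(tert-butyl)dimethylsilane | C[C@@H](O[Si](C)(C)C(C)(C)C)C#C | intermediate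
18 | (R)-3-[(tert-butyldimethylsilyl)oxy]-2-methylenebutanoic acid | C[C@@H](O[Si](C)(C)C(C)(C)C)C(=C)C(=O)O | intermediate
19 | (4Z,6R,7R,8S,10R)-6-{[(3R)-3-[(tert-butyldimethylsilyl)oxy]-2-methylenebutanoyl]oxy}-1-oxo-3,10-epoxygermacra-2,4,11(13)-trien-12,8-olide | C=C1C(=O)O[C@H]2C[C@@]3(C)OC(=CC3=O)/C(C)=C\[C@@H](OC(=O)C(=C)[C@@H](C)O[Si](C)(C)C(C)(C)C)[C@H]12 | intermediate
20 | (4Z,6R,7R,8S,10R)-6-{[(3R)-3-hydroxy-2-methylenebutanoyl]oxy}-1-oxo-3,10-epoxygermacra-2,4,11(13)-trien-12,8-olide | C=C1C(=O)O[C@H]2C[C@@]3(C)OC(=CC3=O)/C(C)=C\[C@@H](OC(=O)C(=C)[C@@H](C)O)[C@H]12 | target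

**Step count**
Total: 13 steps. Longest linear sequence: 11 steps (steps 1–9, 12, 13); steps 10–11 form the two-step side-chain branch.

**Three steps most likely to fail, with fallbacks**

Step 2 (the proposed alkynylation). The risk is low enantioselectivity or base-induced self-condensation of biacetyl. The fallback uses known chemistry, sets out from 2 and comes back at 4. Enantioselective alkynylation of ethyl pyruvate with 2 (Zn(OTf)2, chiral β-amino alcohol ligand, Et3N, toluene, 70 °C) gives ethyl (2R,5Z)-7-[(tert-butyldimethylsilyl)oxy]-2-hydroxy-2,5-dimethylhept-5-en-3-ynoate F1. Treatment with MeNHOMe·HCl and i-PrMgCl converts it into (2R,5Z)-7-[(tert-butyldimethylsilyl)oxy]-2-hydroxy-N-methoxy-N,2,5-trimethylhept-5-en-3-ynamide F2, and MeMgBr (THF, 0 °C) then gives 4. This costs two extra steps.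

Step 5 (gold-catalysed heterocyclization/1,2-methyl shift). The risks are Lewis-acid-induced β-elimination of the acyloxy ketone and interference from the enyne or the silyl ether. The fallback sets out from 8 and comes back at 11; it uses the halonium-induced version of the same cyclization/1,2-shift and acylates only after the ketone at C10 is gone. TESOTf and 2,6-lutidine convert 8 into (3S,6R,9Z)-11-[(tert-butyldimethylsilyl)oxy]-6,9-dimethyl-3,6-bis[(triethylsilyl)oxy]undeca-1,9-dien-7-yn-5-one F3. N-Iodosuccinimide in CH2Cl2 then gives (2R)-5-[(2Z)-4-[(tert-butyldimethylsilyl)oxy]but-2-en-2-yl]-4-iodo-2-methyl-2-[(2S)-2-[(triethylsilyl)oxy]but-3-en-1-yl]furan-3(2H)-one F4. Zinc dust with aqueous NH4Cl in THF removes the iodine to give (2R)-5-[(2Z)-4-[(tert-butyldimethylsilyl)oxy]but-2-en-2-yl]-2-methyl-2-[(2S)-2-[(triethylsilyl)oxy]but-3-en-1-yl]furan-3(2H)-one F5. PPTS in MeOH at 0 °C cleaves the triethylsilyl ether selectively to give (2R)-5-[(2Z)-4-[(tert-butyldimethylsilyl)oxy]but-2-en-2-yl]-2-[(2S)-2-hydroxybut-3-en-1-yl]-2-methylfuran-3(2H)-one F6, which is esterified with 9 (DIC, DMAP) to give 11.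

Step 9 (chromium-mediated macrocyclization). The risks are oligomerization and, above all, the wrong configuration at C6 if the ring forces a non-chair transition state. The fallback sets out from 14 and comes back at 19. If the closure delivers mainly the C6 epimer, (4Z,6S,7S,8S,10R)-6-hydroxy-1-oxo-3,10-epoxygermacra-2,4,11(13)-trien-12,8-olide F7, this is not discarded. Mitsunobu esterification of it with acid 18 (PPh3, DIAD, toluene, 0 °C) inverts C6 while installing the side chain and gives 19 directly, replacing step 12.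

**Further compounds**
F1 | step 2 | ethyl (2R,5Z)-7-[(tert-butyldimethylsilyl)oxy]-2-hydroxy-2,5-dimethylhept-5-en-3-ynoate | CCOC(=O)[C@](C)(O)C#C/C(C)=C\CO[Si](C)(C)C(C)(C)C
F2 | step 2 | (2R,5Z)-7-[(tert-butyldimethylsilyl)oxy]-2-hydroxy-N-methoxy-N,2,5-trimethylhept-5-en-3-ynamide | CON(C)C(=O)[C@](C)(O)C#C/C(C)=C\CO[Si](C)(C)C(C)(C)C
F3 | step 5 | (3S,6R,9Z)-11-[(tert-butyldimethylsilyl)oxy]-6,9-dimethyl-3,6-bis[(triethylsilyl)oxy]undeca-1,9-dien-7-yn-5-one | C=C[C@@H](O[Si](CC)(CC)CC)CC(=O)[C@](C)(O[Si](CC)(CC)CC)C#C/C(C)=C\CO[Si](C)(C)C(C)(C)C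
F4 | step 5 | (2R)-5-[(2Z)-4-[(tert-butyldimethylsilyl)oxy]but-2-en-2-yl]-4-iodo-2-methyl-2-[(2S)-2-[(triethylsilyl)oxy]but-3-en-1-yl]furan-3(2H)-one | C=C[C@@H](O[Si](CC)(CC)CC)C[C@@]1(C)OC(=C(I)C1=O)/C(C)=C\CO[Si](C)(C)C(C)(C)C
F5 | step 5 | (2R)-5-[(2Z)-4-[(tert-butyldimethylsilyl)oxy]but-2-en-2-yl]-2-methyl-2-[(2S)-2-[(triethylsilyl)oxy]but-3-en-1-yl]furan-3(2H)-one | C=C[C@@H](O[Si](CC)(CC)CC)C[C@@]1(C)OC(=CC1=O)/C(C)=C\CO[Si](C)(C)C(C)(C)C
F6 | step 5 | (2R)-5-[(2Z)-4-[(tert-butyldimethylsilyl)oxy]but-2-en-2-yl]-2-[(2S)-2-hydroxybut-3-en-1-yl]-2-methylfuran-3(2H)-one | C=C[C@@H](O)C[C@@]1(C)OC(=CC1=O)/C(C)=C\CO[Si](C)(C)C(C)(C)C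
F7 | step 9 | (4Z,6S,7S,8S,10R)-6-hydroxy-1-oxo-3,10-epoxygermacra-2,4,11(13)-trien-12,8-olide | C=C1C(=O)O[C@H]2C[C@@]3(C)OC(=CC3=O)/C(C)=C\[C@H](O)[C@H]12
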